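The earlier runs and the new flask are calculated on assumed constants; noise was put on by code.

Start from the beta run, whose readings at 3.00 h and 4.00 h, 34.8% and 34.9%, lie closer together than the scatter of 0.5 percentage points, so treat that level as a ceiling, set it beside the last readings of the alpha and epsilon runs, and take as the ceiling share, the fraction of consumed substrate that stands as target (its selectivity), the mean of the three, 35.4%, so that target is reckoned as this share times the fraction of substrate consumed.

| flask | substrate | solid reagent | remark | time |
|---|---|---|---|---|
| alpha | 1 M | 1.5 M | run made earlier |  |
| epsilon | 1 M | 2.2 M | run made earlier |  |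
| beta | 0.50 M | 3 M | run made earlier |  |
| flask | 1.0 M | 3.00 M |  | 4.0 h |

| run | time / h | target / % |
|---|---|---|
| alpha | 0.333 | 3.5 |
| alpha | 0.667 | 10.8 |
| alpha | 1.00 | 15.2 |
| alpha | 2.00 | 27.7 |
| alpha | 4.00 | 35.5 |
| epsilon | 0.333 | 4.3 |
| epsilon | 1.00 | 16.1 |
| epsilon | 2.00 | 27.8 |
| epsilon | 3.00 | 33.5 |
| epsilon | 4.00 | 35.8 |
| beta | 0.833 | 16.8 |
| beta | 1.50 | 26.5 |
| beta | 2.50 | 33.0 |
| beta | 3.00 | 34.8 |
| beta | 4.00 | 34.9 |

(each reading ± 0.5 percentage points)

- given per volume of solution although it is solid: solid reagent
- at the start none of the solid reagent is in solution

- violet: doubling the solubility of the solid reagent, all else as stated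
- teal: doubling the dissolution coefficient of the solid reagent, all else as stated

1. how much target there is at 4.0 h, in percent of the substrate charged
2. the change that raises the amount of target at 4.0 h, in percent of the substrate charged most ("none" if none brings more than 2 percentage points) (violet / teal / none)
3. amount of target at 4.0 h, in percent of the substrate charged, after teal

Climb the time scales from the shortest. Over its first 0.333 h the alpha run gains 3.5% and over the next step of like length 7.3 points, which is more, so read a lag, since the solid reagent starts with none in solution. On the next rung target passes 17.7% between 1.00 h and 2.00 h, and at 2.00 h the alpha and epsilon runs read 27.7% and 27.8% with solid charges of 1.5 M and 2.2 M, so count the solid load as out of play in that range. On the last rung the beta run, with 0.50 M of substrate, has reached its ceiling by 3.00 h, while the epsilon run, with 1 M, still gains 2.3 points in its last hour and reads 35.8% at 4.00 h. Expect the flask, with the substrate of the epsilon run and 3.00 M of solid, to stand near the ceiling at 4.0 h, about 35.4%, and expect neither change to clear 2 points, since a faster feed closes the gap to the ceiling without raising the share.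

The forecast gives 35.8%, a little above my ceiling, then none and 35.5% after teal, holding that “the peak height is fixed by selectivity”; its peak differs from my ceiling, for it is a maximum that the forecast expects doubled solubility to overshoot, giving about 32%, whereas my ceiling is a lasting share that a faster feed only approaches.

The flask gives 35.1% of target and the choice none, with violet adding 0.54 points and teal 0.38 points, which brings it to 35.5%.

    substrate + partner → intermediate + by-product (k = 0.0720 M⁻¹ min⁻¹)
    intermediate ⇌ target (K = 3.10, k = 1.40 min⁻¹)
    intermediate ⇌ isomer of the product (K = 4.60, k = 0.560 min⁻¹)
    solid reagent ⇌ partner, rate k4*(cs4 - [partner]) while solid is left; crystals form when [partner] > cs4 (solubility = 0.380 M, k = 0.0390 min⁻¹)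

At 4.0 h the flask has 1.7% of its substrate left, so the ceiling share times the consumed fraction gives 34.8%; read the same flask at 1.5 h, with 38.6% of substrate left, and the share gives 21.7%, where the flask holds 22.5%.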